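3 questions stand on this flask, and one reagent balance answers the later two.

| flask | substrate | reagent | remark | time |
|---|---|---|---|---|
| ash | 0.20 M | 0.60 equiv | run made earlier |  |
| larch | 0.20 M | 2.4 equiv | run made earlier |  |
| flask | 0.20 M | 1.20 equiv |  | 1.5 h |

- ash (time / min: target / %, side product / %): 20.0: 47.2, 6.0; 40.0: 48.5, 6.0; 50.0: 48.2, 6.2; 80.0: 48.1, 6.4
- larch (time / min: target / %, side product / %): 6.00: 58.8, 42.3; 12.0: 58.3, 42.0; 30.0: 58.0, 42.5; 80.0: 58.6, 42.0

(scatter of a reading: 0.5 percentage points)

- share of target in target plus side product at 5.0 s
- share of target in target plus side product at 1.5 h
- which of target and side product there is more of at 1.5 h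

- the earlier runs were read with a standard deviation of 0.5 percentage points

We build the flask one process at a time. We start from the main step, one reagent per substrate giving target, which on the 1.20 equiv of this flask reckons to reagent over. The second step is read from the runs. In ash, target plus twice side product comes to 60.5% of the substrate, against a charge of 0.60 equiv, so side product costs two reagents. In larch, target plus side product comes to 100%. If substrate and reagent both end in products, subtracting these two balances puts side product at 20.0%: this is the closing side product P_c, the reagent charged above one equivalent. The share of target (the selectivity) is then 80.0%.

The rest enters as a correction. Let g be the substrate charge found in neither product: with the reagent all in products, each percent of g adds one percent to side product and takes two from target, so our end share lies just under 80.0%. Ash gave a share of 89.0% and reagent-rich larch 58.1%, so the share read lower with more reagent; this flask starts with its whole charge of reagent, and we put its early share below its end share. We give that gap no size, since the earliest reading stands at 6.00 min, later than 5.0 s.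

The forecast said 65% (61.5% to 69%) early and 80.5% (78% to 82.5%) at the end, which is above our 80.0%, with target ahead: “The target is therefore not over-reacting and the products are kinetically frozen.”

The flask gives 76.8% early and 78.8% at the end, with target ahead.

    substrate ⇌ intermediate A (K = 1.87, k = 0.0252 s⁻¹)
    substrate + reagent ⇌ intermediate B (K = 11.0 M⁻¹, k = 0.0486 M⁻¹ s⁻¹)
    reagent + intermediate B → side product (k = 0.203 M⁻¹ s⁻¹)
    reagent + intermediate A → target (k = 0.323 M⁻¹ s⁻¹)

In the flask, half of the turnover of substrate with reagent to intermediate B up to the asked time was done by 0.204 min, and at 0.150 h side product stood at 20.8% with 3.65% of the reagent left, against 20.9% side product at the end. From then to 1.50 h, reagent with intermediate A took target from 73.6% to 78.0%, leaving 0.11% of the reagent, 0.375% substrate and 0.699% intermediate A; P_c plus that g, less the reagent left, reads 20.9% against 20.9%. In a neighbour flask, with 0.50 M of substrate at the same equivalents, reagent ended at 0% of its charge and g at 11.9%; P_c plus g reads 31.9%, and that neighbour holds 31.9% side product.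

Readings and results were computed for an exercise, noise included.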